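**Retrosynthetic overview**

- The C40 chain is cut at C11=C12 and C11'=C12' into a ring-end C15 phosphonium salt, the C10 trienedial and an open-chain C15 phosphonium salt. Two Wittig reactions join them with all four hydroxyls free, so there is no final deprotection.
- The ring-end salt comes from (3S,4R)-3,4-dihydroxy-β-ionone (vinyl Grignard, then PPh3·HBr). Its C4–O bond is made by anodic allylic C–H oxidation of (3R)-3-O-Boc-β-ionone with capture by the Boc group, which places O4 cis to O3.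
- The O-Boc-β-ionone comes from the enol triflate of O-Boc-(4R,6R)-actinol and butenone (Heck). The carbocycle is bought; the only ring made is the transient five-membered carbonate.
- The open-chain salt comes from a (9S)-trienone, built by two olefinations of (4R)-2,2,5,5-tetramethyl-1,3-dioxolane-4-carbaldehyde, itself made from methyl (S)-glycerate acetonide (C2').

Assumption: the target is taken as drawn, (3S,4R,2'S) and all-E; actinol, the glycerate ester, the trienedial and the cyanophosphonate (E isomer) are purchased.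

**Route**

Step 1
Reactants: 1 (4R,6R)-4-hydroxy-2,2,6-trimethylcyclohexan-1-one (actinol)
Product: 2 tert-butyl (1R,5R)-3,3,5-trimethyl-4-oxocyclohexyl carbonate
Conditions: Boc2O, DMAP (cat.), CH2Cl2, 25 °C
Reagents that add atoms: di-tert-butyl dicarbonate, CC(C)(C)OC(=O)OC(=O)OC(C)(C)C
Why: DMAP-catalysed O-acylation gives the Boc carbonate, which protects the hydroxyl and later acts as the internal oxygen nucleophile; no stereocentre is touched.

Step 2
Reactants: 2 tert-butyl (1R,5R)-3,3,5-trimethyl-4-oxocyclohexyl carbonate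
Product: 3 (4R)-4-[(tert-butoxycarbonyl)oxy]-2,6,6-trimethylcyclohex-1-en-1-yl trifluoromethanesulfonate
Conditions: KN(SiMe3)2, THF, –78 °C; then PhNTf2, –78 → 0 °C
Reagents that add atoms: N-phenylbis(trifluoromethanesulfonimide), O=S(=O)(N(c1ccccc1)S(=O)(=O)C(F)(F)F)C(F)(F)F
Why: The ketone has a single α-hydrogen, so the enolate forms in one direction and is O-triflated (enol triflate formation); the methyl-bearing stereocentre is erased and the carbinol centre is unaffected.

Step 3
Reactants: 3 (4R)-4-[(tert-butoxycarbonyl)oxy]-2,6,6-trimethylcyclohex-1-en-1-yl trifluoromethanesulfonate; 4 but-3-en-2-one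
Product: 5 tert-butyl (1R)-3,5,5-trimethyl-4-[(1E)-3-oxobut-1-en-1-yl]cyclohex-3-en-1-yl carbonate
Conditions: Pd(OAc)2 (5 mol %), PPh3 (10 mol %), Et3N, DMF, 75 °C
Reagents that add atoms: none
Why: Mizoroki–Heck alkenylation: zerovalent palladium inserts into the C–OTf bond, and syn-carbopalladation of butenone followed by β-hydride elimination gives the E-dienone.

Step 4
Reactants: 5 tert-butyl (1R)-3,5,5-trimethyl-4-[(1E)-3-oxobut-1-en-1-yl]cyclohex-3-en-1-yl carbonate
Product: 7 (3E)-4-[(3R,4S)-3,4-dihydroxy-2,6,6-trimethylcyclohex-1-en-1-yl]but-3-en-2-one, via cis-fused cyclic carbonate 6 (not isolated)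
Conditions: tetrachloro-N-hydroxyphthalimide (20 mol %), 2,6-lutidine, LiBF4, MeCN/(CF3)2CHOH 9:1, reticulated vitreous carbon anode, Ni cathode, undivided cell, constant current, N2, 25 °C; then K2CO3 (cat.), MeOH, 0 °C
Reagents that add atoms: none
Why: Proposed new method: electrochemical allylic C–H oxygenation with internal capture, in which the anodically generated tetrachlorophthalimide N-oxyl abstracts a ring C4–H (the only secondary allylic C–H, the radical being delocalised over the dienone), the radical is taken to the allyl cation at the anode (directly or through its N-oxyl adduct), the carbonyl oxygen of the neighbouring O-Boc group closes a five-membered ring onto C4 and tert-butyl cation leaves as isobutene, so the C4–O bond can only form cis to the bought C3–O (4R) before methanolysis frees the diol; the closest known chemistry is N-hydroxyphthalimide-mediated electrochemical allylic C–H oxidation and Boc-carbonate capture of iodonium or allyl cations (iodocarbonate cyclisation).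

Step 5
Reactants: 7 (3E)-4-[(3R,4S)-3,4-dihydroxy-2,6,6-trimethylcyclohex-1-en-1-yl]but-3-en-2-one
Product: 8 (1S,2R)-4-[(1E)-3-hydroxy-3-methylpenta-1,4-dien-1-yl]-3,5,5-trimethylcyclohex-3-ene-1,2-diol (both carbinol epimers)
Conditions: CH2=CHMgBr (4 equiv), THF, –30 → 0 °C; then H2O
Reagents that add atoms: vinylmagnesium bromide, C=C[Mg]Br
Why: Grignard 1,2-addition to the methyl ketone after deprotonation of the two hydroxyls, as in the vinyl-β-ionol synthesis; the new carbinol centre is lost in step 6, so its configuration does not matter.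

Step 6
Reactants: 8 (1S,2R)-4-[(1E)-3-hydroxy-3-methylpenta-1,4-dien-1-yl]-3,5,5-trimethylcyclohex-3-ene-1,2-diol
Product: 9 {(2E,4E)-5-[(3R,4S)-3,4-dihydroxy-2,6,6-trimethylcyclohex-1-en-1-yl]-3-methylpenta-2,4-dien-1-yl}triphenylphosphonium bromide
Conditions: PPh3·HBr (1.0 equiv), MeOH, 0 → 25 °C
Reagents that add atoms: triphenylphosphine hydrobromide, Br.c1ccc(cc1)P(c1ccccc1)c1ccccc1
Why: The acid ionises only the tertiary, doubly allylic carbinol (the secondary C4–OH has a β-hydroxyl and is far slower), and PPh3 captures the cation at the unhindered terminus with allylic transposition (SN1' phosphonium salt formation, as for the zeaxanthin C15 salt); C3 and C4 are untouched.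

Step 7
Reactants: 9 {(2E,4E)-5-[(3R,4S)-3,4-dihydroxy-2,6,6-trimethylcyclohex-1-en-1-yl]-3-methylpenta-2,4-dien-1-yl}triphenylphosphonium bromide; 10 (2E,4E,6E)-2,7-dimethylocta-2,4,6-trienedial
Product: 11 (2E,4E,6E,8E,10E,12E)-13-[(3R,4S)-3,4-dihydroxy-2,6,6-trimethylcyclohex-1-en-1-yl]-2,7,11-trimethyltrideca-2,4,6,8,10,12-hexaenal
Conditions: 10 (3 equiv), NaOMe, MeOH/CH2Cl2, 0 → 25 °C; then EtOH, 78 °C (Z → E)
Reagents that add atoms: none
Why: Wittig reaction of the semi-stabilised ylide with excess dialdehyde gives mono-olefination (the product aldehyde is less electrophilic), the free hydroxyls are only deprotonated, and the hindered 11Z isomer equilibrates thermally to E.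

Step 8
Reactants: 12 methyl (4S)-2,2-dimethyl-1,3-dioxolane-4-carboxylate
Product: 13 2-[(4S)-2,2-dimethyl-1,3-dioxolan-4-yl]propan-2-ol
Conditions: MeMgBr (2.5 equiv), THF, 0 → 25 °C; then H2O
Reagents that add atoms: methylmagnesium bromide, C[Mg]Br
Why: Double Grignard addition to the ester builds the tertiary carbinol (future C1'); the bought stereocentre (future C2') is carried through unchanged.

Step 9
Reactants: 13 2-[(4S)-2,2-dimethyl-1,3-dioxolan-4-yl]propan-2-ol
Product: 14 [(4S)-2,2,5,5-tetramethyl-1,3-dioxolan-4-yl]methanol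
Conditions: p-TsOH·H2O (5 mol %), acetone, 25 °C
Reagents that add atoms: none
Why: Acid-catalysed acetonide migration under thermodynamic control to the more substituted dioxolane (gem-dialkyl effect) frees the primary hydroxyl; no C–O bond at the stereocentre is broken.

Step 10
Reactants: 14 [(4S)-2,2,5,5-tetramethyl-1,3-dioxolan-4-yl]methanol
Product: 15 (4R)-2,2,5,5-tetramethyl-1,3-dioxolane-4-carbaldehyde
Conditions: Dess–Martin periodinane, CH2Cl2, 0 → 25 °C
Reagents that add atoms: none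
Why: Dess–Martin oxidation of the primary alcohol under near-neutral conditions that do not epimerise the α-alkoxy aldehyde (the descriptor changes to R only by priority).

Step 11
Reactants: 15 (4R)-2,2,5,5-tetramethyl-1,3-dioxolane-4-carbaldehyde; 16 diethyl [(2E)-3-cyano-2-methylprop-2-en-1-yl]phosphonate
Product: 17 (2E,4E)-3-methyl-5-[(4S)-2,2,5,5-tetramethyl-1,3-dioxolan-4-yl]penta-2,4-dienenitrile
Conditions: LiN(SiMe3)2, THF, –78 → 0 °C
Reagents that add atoms: none
Why: Horner–Wadsworth–Emmons olefination with the stabilised C5 phosphonate anion gives the new E double bond and keeps the E geometry of the reagent; the low temperature preserves the α-stereocentre.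

Step 12
Reactants: 17 (2E,4E)-3-methyl-5-[(4S)-2,2,5,5-tetramethyl-1,3-dioxolan-4-yl]penta-2,4-dienenitrile
Product: 19 (2E,4E,6S)-6,7-dihydroxy-3,7-dimethylocta-2,4-dienal, via acetonide dienal 18 (not isolated)
Conditions: i-Bu2AlH, CH2Cl2, –78 °C; then 2 M HCl, THF, 25 °C
Reagents that add atoms: water, O
Why: Partial hydride reduction of the nitrile to the iminoalane and acid hydrolysis give the dienal, and the same aqueous acid cleaves the acetonide cleanly because a cation at the allylic carbinol would be conjugated to the enal and does not form.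

Step 13
Reactants: 19 (2E,4E,6S)-6,7-dihydroxy-3,7-dimethylocta-2,4-dienal; 20 1-(triphenyl-λ5-phosphanylidene)propan-2-one
Product: 21 (3E,5E,7E,9S)-9,10-dihydroxy-6,10-dimethylundeca-3,5,7-trien-2-one
Conditions: THF, 60 °C
Reagents that add atoms: none
Why: Wittig reaction of a stabilised ylide is E-selective, neutral and tolerant of the free diol.

Step 14
Reactants: 21 (3E,5E,7E,9S)-9,10-dihydroxy-6,10-dimethylundeca-3,5,7-trien-2-one
Product: 22 (4E,6E,8E,10S)-3,7,11-trimethyldodeca-1,4,6,8-tetraene-3,10,11-triol (both C3 epimers)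
Conditions: CH2=CHMgBr (4 equiv), THF, –30 → 0 °C; then H2O
Reagents that add atoms: vinylmagnesium bromide, C=C[Mg]Br
Why: Grignard 1,2-addition to the methyl ketone, as for vinyl-pseudoionol; the new carbinol centre is removed in step 15.

Step 15
Reactants: 22 (4E,6E,8E,10S)-3,7,11-trimethyldodeca-1,4,6,8-tetraene-3,10,11-triol
Product: 23 [(2E,4E,6E,8E,10S)-10,11-dihydroxy-3,7,11-trimethyldodeca-2,4,6,8-tetraen-1-yl]triphenylphosphonium bromide
Conditions: PPh3·HBr (1.0 equiv), MeOH, 0 → 25 °C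
Reagents that add atoms: triphenylphosphine hydrobromide, Br.c1ccc(cc1)P(c1ccccc1)c1ccccc1
Why: SN1' phosphonium salt formation as in step 6: the tertiary bis-allylic carbinol ionises much faster than the secondary C10–OH (β-hydroxylated), and PPh3 adds at the primary terminus; C10 is untouched.

Step 16
Reactants: 11 (2E,4E,6E,8E,10E,12E)-13-[(3R,4S)-3,4-dihydroxy-2,6,6-trimethylcyclohex-1-en-1-yl]-2,7,11-trimethyltrideca-2,4,6,8,10,12-hexaenal; 23 [(2E,4E,6E,8E,10S)-10,11-dihydroxy-3,7,11-trimethyldodeca-2,4,6,8-tetraen-1-yl]triphenylphosphonium bromide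
Product: 24 (3S,4R,2'S)-3',4'-didehydro-1',2'-dihydro-β,ψ-carotene-3,4,1',2'-tetrol (all-E)
Conditions: NaOMe, MeOH/CH2Cl2, 0 → 25 °C; then heptane/EtOH, 80 °C (Z → E), crystallisation
Reagents that add atoms: none
Why: Wittig reaction forms C11'=C12' with all hydroxyls free, and thermal equilibration with crystallisation delivers the all-E polyene; the three stereocentres are remote from the reacting centres.

**Compound list**

1 | (4R,6R)-4-hydroxy-2,2,6-trimethylcyclohexan-1-one | C[C@@H]1C[C@@H](O)CC(C)(C)C1=O | starting material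
2 | tert-butyl (1R,5R)-3,3,5-trimethyl-4-oxocyclohexyl carbonate | C[C@@H]1C[C@@H](OC(=O)OC(C)(C)C)CC(C)(C)C1=O | intermediate
3 | (4R)-4-[(tert-butoxycarbonyl)oxy]-2,6,6-trimethylcyclohex-1-en-1-yl trifluoromethanesulfonate | CC1=C(OS(=O)(=O)C(F)(F)F)C(C)(C)C[C@H](OC(=O)OC(C)(C)C)C1 | intermediate
4 | but-3-en-2-one | C=CC(C)=O | starting material
5 | tert-butyl (1R)-3,5,5-trimethyl-4-[(1E)-3-oxobut-1-en-1-yl]cyclohex-3-en-1-yl carbonate | CC1=C(/C=C/C(C)=O)C(C)(C)C[C@H](OC(=O)OC(C)(C)C)C1 | intermediate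
6 | (3aS,7aR)-5,5,7-trimethyl-6-[(1E)-3-oxobut-1-en-1-yl]-3a,4,5,7a-tetrahydro-1,3-benzodioxol-2-one (cis-fused carbonate) | CC1=C(/C=C/C(C)=O)C(C)(C)C[C@@H]2OC(=O)O[C@H]12 | intermediate
7 | (3E)-4-[(3R,4S)-3,4-dihydroxy-2,6,6-trimethylcyclohex-1-en-1-yl]but-3-en-2-one | CC1=C(/C=C/C(C)=O)C(C)(C)C[C@H](O)[C@@H]1O | intermediate
8 | (1S,2R)-4-[(1E)-3-hydroxy-3-methylpenta-1,4-dien-1-yl]-3,5,5-trimethylcyclohex-3-ene-1,2-diol | CC1=C(/C=C/C(C)(O)C=C)C(C)(C)C[C@H](O)[C@@H]1O | intermediate
9 | {(2E,4E)-5-[(3R,4S)-3,4-dihydroxy-2,6,6-trimethylcyclohex-1-en-1-yl]-3-methylpenta-2,4-dien-1-yl}triphenylphosphonium bromide | CC1=C(/C=C/C(C)=C/C[P+](c2ccccc2)(c2ccccc2)c2ccccc2)C(C)(C)C[C@H](O)[C@@H]1O.[Br-] | intermediate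
10 | (2E,4E,6E)-2,7-dimethylocta-2,4,6-trienedial | O=C/C(C)=C/C=C/C=C(C)/C=O | starting material
11 | (2E,4E,6E,8E,10E,12E)-13-[(3R,4S)-3,4-dihydroxy-2,6,6-trimethylcyclohex-1-en-1-yl]-2,7,11-trimethyltrideca-2,4,6,8,10,12-hexaenal | CC1=C(/C=C/C(C)=C/C=C/C(C)=C/C=C/C=C(C)/C=O)C(C)(C)C[C@H](O)[C@@H]1O | intermediate
12 | methyl (4S)-2,2-dimethyl-1,3-dioxolane-4-carboxylate | COC(=O)[C@@H]1COC(C)(C)O1 | starting material
13 | 2-[(4S)-2,2-dimethyl-1,3-dioxolan-4-yl]propan-2-ol | CC(C)(O)[C@@H]1COC(C)(C)O1 | intermediate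
14 | [(4S)-2,2,5,5-tetramethyl-1,3-dioxolan-4-yl]methanol | OC[C@@H]1OC(C)(C)OC1(C)C | intermediate
15 | (4R)-2,2,5,5-tetramethyl-1,3-dioxolane-4-carbaldehyde | O=C[C@@H]1OC(C)(C)OC1(C)C | intermediate
16 | diethyl [(2E)-3-cyano-2-methylprop-2-en-1-yl]phosphonate | CCOP(=O)(OCC)C/C(C)=C/C#N | starting material
17 | (2E,4E)-3-methyl-5-[(4S)-2,2,5,5-tetramethyl-1,3-dioxolan-4-yl]penta-2,4-dienenitrile | N#C/C=C(C)/C=C/[C@@H]1OC(C)(C)OC1(C)C | intermediate
18 | (2E,4E)-3-methyl-5-[(4S)-2,2,5,5-tetramethyl-1,3-dioxolan-4-yl]penta-2,4-dienal | O=C/C=C(C)/C=C/[C@@H]1OC(C)(C)OC1(C)C | intermediate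
19 | (2E,4E,6S)-6,7-dihydroxy-3,7-dimethylocta-2,4-dienal | O=C/C=C(C)/C=C/[C@H](O)C(C)(C)O | intermediate
20 | 1-(triphenyl-λ5-phosphanylidene)propan-2-one | CC(=O)C=P(c1ccccc1)(c1ccccc1)c1ccccc1 | starting material
21 | (3E,5E,7E,9S)-9,10-dihydroxy-6,10-dimethylundeca-3,5,7-trien-2-one | CC(=O)/C=C/C=C(C)/C=C/[C@H](O)C(C)(C)O | intermediate
22 | (4E,6E,8E,10S)-3,7,11-trimethyldodeca-1,4,6,8-tetraene-3,10,11-triol | C=CC(C)(O)/C=C/C=C(C)/C=C/[C@H](O)C(C)(C)O | intermediate
23 | [(2E,4E,6E,8E,10S)-10,11-dihydroxy-3,7,11-trimethyldodeca-2,4,6,8-tetraen-1-yl]triphenylphosphonium bromide | C(/C=C(C)/C=C/C=C(C)/C=C/[C@H](O)C(C)(C)O)[P+](c1ccccc1)(c1ccccc1)c1ccccc1.[Br-] | intermediate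
24 | (3S,4R,2'S)-3',4'-didehydro-1',2'-dihydro-β,ψ-carotene-3,4,1',2'-tetrol | CC1=C(/C=C/C(C)=C/C=C/C(C)=C/C=C/C=C(C)/C=C/C=C(C)/C=C/C=C(C)/C=C/[C@H](O)C(C)(C)O)C(C)(C)C[C@H](O)[C@@H]1O | target

**Step count and risks**

Total step count: 16. Longest linear sequence: 9 (steps 8 to 15, then step 16); the ring branch is 8 (steps 1 to 7, then step 16).

Steps most likely to fail:

Step 4 (the new electrochemical step). Hydrogen abstraction could favour the ring methyl, or the allyl radical could stall as its N-oxyl adduct. The fallback sets out from 5 and uses known chemistry. Wohl–Ziegler bromination (NBS, (PhCO2)2 cat., CCl4, 60 °C) at the ring allylic CH2 gives tert-butyl (1S,2RS)-2-bromo-3,5,5-trimethyl-4-[(1E)-3-oxobut-1-en-1-yl]cyclohex-3-en-1-yl carbonate F1. AgOSO2CF3 with 2,6-lutidine in MeCN then ionises the allylic bromide, and the neighbouring O-Boc group closes onto C4 with loss of isobutene. The ring fusion again allows only the cis carbonate, so the fallback comes back to the route at 6, which is methanolysed to 7 as in step 4.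

Step 6 (salt formation beside a free allylic 4-hydroxyl). If C4–OH ionises competitively, the fallback sets out from 7 and masks the diol. t-BuMe2SiOSO2CF3 with 2,6-lutidine gives (3E)-4-[(3R,4S)-3,4-bis{[tert-butyl(dimethyl)silyl]oxy}-2,6,6-trimethylcyclohex-1-en-1-yl]but-3-en-2-one F2. CH2=CHMgBr gives (1E)-1-[(3R,4S)-3,4-bis{[tert-butyl(dimethyl)silyl]oxy}-2,6,6-trimethylcyclohex-1-en-1-yl]-3-methylpenta-1,4-dien-3-ol F3. PPh3·HBr in CH2Cl2 gives {(2E,4E)-5-[(3R,4S)-3,4-bis{[tert-butyl(dimethyl)silyl]oxy}-2,6,6-trimethylcyclohex-1-en-1-yl]-3-methylpenta-2,4-dien-1-yl}triphenylphosphonium bromide F4. HF·pyridine in THF removes the silyl groups from the acid-stable salt, and the fallback comes back to the route at 9.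

Step 9 (acetonide migration). If the equilibrium does not favour the tetramethyl dioxolane, the fallback sets out from 13 and differentiates the hydroxyls stepwise. Aqueous AcOH gives (2S)-3-methylbutane-1,2,3-triol F5. t-BuMe2SiCl with imidazole silylates only the primary hydroxyl to give (2S)-1-{[tert-butyl(dimethyl)silyl]oxy}-3-methylbutane-2,3-diol F6. 2,2-Dimethoxypropane with pyridinium p-toluenesulfonate gives tert-butyl(dimethyl){[(4S)-2,2,5,5-tetramethyl-1,3-dioxolan-4-yl]methoxy}silane F7. n-Bu4NF then frees the primary alcohol, and the fallback comes back to the route at 14.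

**Further compounds**

F1 | step 4 | tert-butyl (1S,2RS)-2-bromo-3,5,5-trimethyl-4-[(1E)-3-oxobut-1-en-1-yl]cyclohex-3-en-1-yl carbonate | CC1=C(/C=C/C(C)=O)C(C)(C)C[C@H](OC(=O)OC(C)(C)C)C1Br
F2 | step 6 | (3E)-4-[(3R,4S)-3,4-bis{[tert-butyl(dimethyl)silyl]oxy}-2,6,6-trimethylcyclohex-1-en-1-yl]but-3-en-2-one | CC1=C(/C=C/C(C)=O)C(C)(C)C[C@H](O[Si](C)(C)C(C)(C)C)[C@@H]1O[Si](C)(C)C(C)(C)C
F3 | step 6 | (1E)-1-[(3R,4S)-3,4-bis{[tert-butyl(dimethyl)silyl]oxy}-2,6,6-trimethylcyclohex-1-en-1-yl]-3-methylpenta-1,4-dien-3-ol | CC1=C(/C=C/C(C)(O)C=C)C(C)(C)C[C@H](O[Si](C)(C)C(C)(C)C)[C@@H]1O[Si](C)(C)C(C)(C)C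
F4 | step 6 | {(2E,4E)-5-[(3R,4S)-3,4-bis{[tert-butyl(dimethyl)silyl]oxy}-2,6,6-trimethylcyclohex-1-en-1-yl]-3-methylpenta-2,4-dien-1-yl}triphenylphosphonium bromide | CC1=C(/C=C/C(C)=C/C[P+](c2ccccc2)(c2ccccc2)c2ccccc2)C(C)(C)C[C@H](O[Si](C)(C)C(C)(C)C)[C@@H]1O[Si](C)(C)C(C)(C)C.[Br-]
F5 | step 9 | (2S)-3-methylbutane-1,2,3-triol | OC[C@H](O)C(C)(C)O
F6 | step 9 | (2S)-1-{[tert-butyl(dimethyl)silyl]oxy}-3-methylbutane-2,3-diol | CC(C)(C)[Si](C)(C)OC[C@H](O)C(C)(C)O
F7 | step 9 | tert-butyl(dimethyl){[(4S)-2,2,5,5-tetramethyl-1,3-dioxolan-4-yl]methoxy}silane | CC(C)(C)[Si](C)(C)OC[C@@H]1OC(C)(C)OC1(C)C
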